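**Retrosynthetic overview**

1. The target is ent-labda-8(17),12E,14-triene-18,19-diyl diacetate. Its trans-decalin (rings A and B) with C5, C9 and C10 is taken unchanged from andrographolide 1, in which C4 already carries the oxygenated C19 beside the C18 methyl and the equatorial O3 lies gauche to that methyl.
2. Disconnections: C8=C17 and C14=C15 (double Wittig methylenation), C12=C13 (formylethylidene Wittig on a C12 aldehyde), C3–O (Barton–McCombie), C18–O (silicon-tethered C–H oxidation directed from O3).
3. Ozonolysis of 19-O-acetylandrographolide removes C13–C16 and C17. The C8 ketone and C12 aldehyde so formed are both masked as dioxolanes in one operation, so that no alkene or free carbonyl group meets the iridium hydride chemistry and no redox detour is needed at C12.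
4. No carbocycle is built. Rings A and B come from 1, the two dioxolanes are protective, and the only ring closed on purpose is the oxasilolane O3–Si–C18–C4–C3 of the key step, which oxidation opens again. Once O18 is acetylated, C4 is no longer stereogenic and O3 is removed.

Key step: step 5

Remark: ent-labdane numbering of andrographolide is used throughout (O3 secondary hydroxyl, C18 methyl and C19 hydroxymethyl on C4, C20 methyl on C10); the acetate placed on O19 in step 1 is kept to the end as one of the two acetates of the target.

**Route**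

Step 1
Reactants: 1 andrographolide; 2 acetic anhydride
Product: 3 19-O-acetylandrographolide
Conditions: Ac2O (1.1 equiv), pyridine, 0 °C
Reagents that add atoms: acetic anhydride 2, CC(=O)OC(C)=O
Why: Selective O-acylation of the only primary hydroxyl (C19) should prevail over the secondary O3 next to quaternary C4 and the allylic O14 with a slight excess of anhydride at 0 °C, and an acetate that strays onto O14 is of no consequence because that carbon leaves with the lactone in step 2.

Step 2
Reactants: 3 19-O-acetylandrographolide
Product: 4 19-acetoxy-3-hydroxy-8-oxo-13,14,15,16,17-pentanor-ent-labdan-12-al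
Conditions: O3, CH2Cl2/MeOH, −78 °C; then Me2S, −78 °C to rt
Reagents that add atoms: ozone, [O-][O+]=O
Why: Ozonolysis with reductive work-up cleaves the electron-rich C8=C17 methylidene and, with excess ozone, the conjugated C12=C13 alkylidene lactone, leaving the C8 ketone and the C12 aldehyde, while C9 should not epimerise because its side chain is equatorial and the work-up is neutral.

Step 3
Reactants: 4 19-acetoxy-3-hydroxy-8-oxo-13,14,15,16,17-pentanor-ent-labdan-12-al; 5 ethylene glycol
Product: 7 19-acetoxy-8,8:12,12-bis(ethylenedioxy)-13,14,15,16,17-pentanor-ent-labdan-3-ol, via mono-dioxolane ketone 6 (not isolated)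
Conditions: HOCH2CH2OH (excess), pTsOH·H2O (cat.), benzene, reflux, Dean–Stark
Reagents that add atoms: ethylene glycol 5, OCCO
Why: Acid-catalysed acetalization with azeotropic removal of water should convert the aldehyde first and then the C8 ketone into 1,3-dioxolanes, masking both carbonyl groups against hydrosilylation while the primary acetate and the free O3 hydroxyl are left alone.

Step 4
Reactants: 7 19-acetoxy-8,8:12,12-bis(ethylenedioxy)-13,14,15,16,17-pentanor-ent-labdan-3-ol; 8 diethylsilane
Product: 9 19-acetoxy-3-[(diethylsilyl)oxy]-8,8:12,12-bis(ethylenedioxy)-13,14,15,16,17-pentanor-ent-labdane (O3–SiHEt2 ether of 7)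
Conditions: Et2SiH2 (1.5 equiv), [Ir(cod)OMe]2 (0.1 mol %), THF, rt; volatiles removed in vacuo, crude used directly
Reagents that add atoms: diethylsilane 8, CC[SiH2]CC
Why: Iridium-catalysed dehydrogenative O-silylation of a secondary alcohol with a dihydrosilane should give the (hydrido)silyl ether with loss of H2 at room temperature, where the ester and the acetals are not reduced, and the excess silane is stripped off before heating.

Step 5
Reactants: 9 19-acetoxy-3-[(diethylsilyl)oxy]-8,8:12,12-bis(ethylenedioxy)-13,14,15,16,17-pentanor-ent-labdane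
Product: 10 oxasilolane (2,2-diethyl-1-oxa-2-silacyclopentane) bridging O3 and C18 of 19-acetoxy-8,8:12,12-bis(ethylenedioxy)-13,14,15,16,17-pentanor-ent-labdane
Conditions: [Ir(cod)OMe]2 (1 mol %), 3,4,7,8-tetramethyl-1,10-phenanthroline (2.5 mol %), norbornene (1.2 equiv), THF, 100 °C, sealed tube
Reagents that add atoms: none
Why: Oxidative addition of the Si–H bond to the phenanthroline-ligated iridium catalyst and transfer of hydrogen to norbornene should give an iridium silyl that cleaves a C18–H bond of the equatorial methyl through a six-membered iridacycle (Ir–Si–O3–C3–C4–C18), after which C–Si reductive elimination releases the oxasilolane. The closest known reaction type is the hydroxyl-directed, iridium-catalysed gamma-C–H silylation of (hydrido)silyl ethers of 4,4-disubstituted 3-hydroxy terpenoids, which functionalises the equatorial methyl on C4. The one ring formed, O3–Si–C18–C4–C3, closes by C18–Si bond formation and is trans-fused to ring A because O3 and C18 are both equatorial and gauche. No stereocentre is created: no bond to C3 or C4 is broken, so both keep the configuration of andrographolide, and silicon carries two ethyl groups. The step needs site selectivity for the primary C18–H bonds over the secondary C19–H bonds next to the acetate, the methylene C–H bonds at C1 and C2 and the tertiary C5–H bond, and this rests on the preference of the catalyst for a primary C–H bond that closes a five-membered ring, C18 being the only methyl within that reach. Chemoselectivity is secured by the substrate, which carries no alkene and no free carbonyl group, only an acetate and two dioxolanes that this catalyst system should leave alone.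

Step 6
Reactants: 10 oxasilolane bridging O3 and C18
Product: 11 19-acetoxy-8,8:12,12-bis(ethylenedioxy)-13,14,15,16,17-pentanor-ent-labdane-3,18-diol
Conditions: 30% aq. H2O2, KHCO3, THF/MeOH, rt to 40 °C
Reagents that add atoms: hydrogen peroxide, OO
Why: Tamao–Fleming oxidation moves C18 from silicon to oxygen with retention and hydrolysis of the Si–O bonds frees the 3,18-diol, while any loss of the acetate or its shift from O19 to O18 under these mildly basic conditions would be repaired in step 7, which acetylates every primary hydroxyl.

Step 7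
Reactants: 11 19-acetoxy-8,8:12,12-bis(ethylenedioxy)-13,14,15,16,17-pentanor-ent-labdane-3,18-diol; 12 acetyl chloride
Product: 13 18,19-diacetoxy-8,8:12,12-bis(ethylenedioxy)-13,14,15,16,17-pentanor-ent-labdan-3-ol
Conditions: AcCl (1.1 equiv), 2,4,6-collidine, CH2Cl2, −78 °C
Reagents that add atoms: acetyl chloride 12, CC(Cl)=O
Why: Selective acetylation of a primary alcohol beside a secondary one with acetyl chloride and a hindered pyridine base at low temperature should leave O3 free, and from here on C4 carries two identical acetoxymethyl groups and is no longer a stereocentre.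

Step 8
Reactants: 13 18,19-diacetoxy-8,8:12,12-bis(ethylenedioxy)-13,14,15,16,17-pentanor-ent-labdan-3-ol
Product: 14 O3-(imidazol-1-ylthiocarbonyl) derivative of 13
Conditions: 1,1'-thiocarbonyldiimidazole, DMAP (cat.), ClCH2CH2Cl, reflux
Reagents that add atoms: 1,1'-thiocarbonyldiimidazole, S=C(n1ccnc1)n1ccnc1
Why: Thioacylation of the remaining secondary hydroxyl under neutral conditions (first half of the Barton–McCombie deoxygenation) avoids the C3 alkoxide that would invite 1,3-acetyl migration from O18 or O19.

Step 9
Reactants: 14 O3-(imidazol-1-ylthiocarbonyl) derivative of 13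
Product: 15 18,19-diacetoxy-8,8:12,12-bis(ethylenedioxy)-13,14,15,16,17-pentanor-ent-labdane
Conditions: Bu3SnH, AIBN (cat.), toluene, reflux
Reagents that add atoms: none
Why: Barton–McCombie radical deoxygenation, in which the stannyl radical adds to sulfur, the C3–O bond fragments to a secondary radical and this takes hydrogen from the tin hydride, should remove O3 and the C3 stereocentre while acetates and acetals stay outside the radical chain.

Step 10
Reactants: 15 18,19-diacetoxy-8,8:12,12-bis(ethylenedioxy)-13,14,15,16,17-pentanor-ent-labdane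
Product: 17 18,19-diacetoxy-8-oxo-13,14,15,16,17-pentanor-ent-labdan-12-al, via 8-oxo 12-dioxolane diacetate 16 (not isolated)
Conditions: 1 M aq. HCl, THF, rt
Reagents that add atoms: water, O
Why: Aqueous acid hydrolysis of the two dioxolanes (the crowded C8 ketal first) should return the ketone and the aldehyde under conditions that primary acetates tolerate and in which water traps the oxocarbenium ions before the 1,4-dicarbonyl compound can cyclodehydrate.

Step 11
Reactants: 17 18,19-diacetoxy-8-oxo-13,14,15,16,17-pentanor-ent-labdan-12-al; 18 2-(triphenylphosphoranylidene)propanal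
Product: 19 (12E)-18,19-diacetoxy-8-oxo-15,17-dinor-ent-labd-12-en-14-al
Conditions: Ph3P=C(CH3)CHO (1.3 equiv), toluene, 80 °C
Reagents that add atoms: 2-(triphenylphosphoranylidene)propanal 18, CC(C=O)=P(c1ccccc1)(c1ccccc1)c1ccccc1
Why: Wittig reaction of a formyl-stabilised ylide should take the aldehyde and not the hindered C8 ketone and, through reversible oxaphosphetane formation, should give the (E)-trisubstituted enal with the formyl group trans to C11.

Step 12
Reactants: 19 (12E)-18,19-diacetoxy-8-oxo-15,17-dinor-ent-labd-12-en-14-al; 20 methyltriphenylphosphonium bromide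
Product: 22 ent-labda-8(17),12E,14-triene-18,19-diyl diacetate (CNP0129553.1), via 8-oxo diene diacetate 21 (not isolated)
Conditions: Ph3PCH3Br (4 equiv), KN(SiMe3)2 (3.8 equiv), THF, 0 °C; then 19, −78 °C to rt
Reagents that add atoms: methyltriphenylphosphonium bromide 20, C[P+](c1ccccc1)(c1ccccc1)c1ccccc1.[Br-]
Why: Double Wittig methylenation should convert the enal aldehyde first in a 1,2 sense and the C8 ketone on warming, giving the C14=C15 vinyl group and the C8=C17 methylidene, with the amide base kept below one equivalent per phosphonium salt so that no free base reaches the acetates or C9.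

**Compound list**

1 | andrographolide | C[C@@]12CC[C@H]([C@@]([C@H]1CCC(=C)[C@H]2C/C=C/3\[C@@H](COC3=O)O)(C)CO)O | starting material
2 | acetic anhydride | CC(=O)OC(C)=O | starting material
3 | 19-O-acetylandrographolide | C[C@@]12CC[C@H]([C@@]([C@H]1CCC(=C)[C@H]2C/C=C/3\[C@@H](COC3=O)O)(C)COC(C)=O)O | intermediate
4 | 19-acetoxy-3-hydroxy-8-oxo-13,14,15,16,17-pentanor-ent-labdan-12-al | O=CC[C@@H]1C(=O)CC[C@@H]2[C@](C)(COC(C)=O)[C@H](O)CC[C@@]12C | intermediate
5 | ethylene glycol | OCCO | starting material
6 | 19-acetoxy-12,12-ethylenedioxy-3-hydroxy-13,14,15,16,17-pentanor-ent-labdan-8-one (mono-dioxolane ketone, not isolated) | C4(OCCO4)C[C@@H]1C(=O)CC[C@@H]2[C@](C)(COC(C)=O)[C@H](O)CC[C@@]12C | intermediate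
7 | 19-acetoxy-8,8:12,12-bis(ethylenedioxy)-13,14,15,16,17-pentanor-ent-labdan-3-ol | C4(OCCO4)C[C@@H]1C3(OCCO3)CC[C@@H]2[C@](C)(COC(C)=O)[C@H](O)CC[C@@]12C | intermediate
8 | diethylsilane | CC[SiH2]CC | starting material
9 | 19-acetoxy-3-[(diethylsilyl)oxy]-8,8:12,12-bis(ethylenedioxy)-13,14,15,16,17-pentanor-ent-labdane (key-step precursor) | C4(OCCO4)C[C@@H]1C3(OCCO3)CC[C@@H]2[C@](C)(COC(C)=O)[C@H](O[SiH](CC)CC)CC[C@@]12C | intermediate
10 | oxasilolane bridging O3 and C18 of 19-acetoxy-8,8:12,12-bis(ethylenedioxy)-13,14,15,16,17-pentanor-ent-labdane (key-step product) | C4(OCCO4)C[C@@H]1C3(OCCO3)CC[C@@H]2[C@@]3(COC(C)=O)C[Si](CC)(CC)O[C@@H]3CC[C@@]12C | intermediate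
11 | 19-acetoxy-8,8:12,12-bis(ethylenedioxy)-13,14,15,16,17-pentanor-ent-labdane-3,18-diol | C4(OCCO4)C[C@@H]1C3(OCCO3)CC[C@@H]2[C@](CO)(COC(C)=O)[C@H](O)CC[C@@]12C | intermediate
12 | acetyl chloride | CC(Cl)=O | starting material
13 | 18,19-diacetoxy-8,8:12,12-bis(ethylenedioxy)-13,14,15,16,17-pentanor-ent-labdan-3-ol | C4(OCCO4)C[C@@H]1C3(OCCO3)CC[C@@H]2C(COC(C)=O)(COC(C)=O)[C@H](O)CC[C@@]12C | intermediate
14 | O3-(imidazol-1-ylthiocarbonyl) derivative of 13 | C4(OCCO4)C[C@@H]1C3(OCCO3)CC[C@@H]2C(COC(C)=O)(COC(C)=O)[C@H](OC(=S)n3ccnc3)CC[C@@]12C | intermediate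
15 | 18,19-diacetoxy-8,8:12,12-bis(ethylenedioxy)-13,14,15,16,17-pentanor-ent-labdane | C4(OCCO4)C[C@@H]1C3(OCCO3)CC[C@@H]2C(COC(C)=O)(COC(C)=O)CCC[C@@]12C | intermediate
16 | 18,19-diacetoxy-12,12-ethylenedioxy-13,14,15,16,17-pentanor-ent-labdan-8-one (8-oxo 12-dioxolane diacetate, not isolated) | C4(OCCO4)C[C@@H]1C(=O)CC[C@@H]2C(COC(C)=O)(COC(C)=O)CCC[C@@]12C | intermediate
17 | 18,19-diacetoxy-8-oxo-13,14,15,16,17-pentanor-ent-labdan-12-al | O=CC[C@@H]1C(=O)CC[C@@H]2C(COC(C)=O)(COC(C)=O)CCC[C@@]12C | intermediate
18 | 2-(triphenylphosphoranylidene)propanal | CC(C=O)=P(c1ccccc1)(c1ccccc1)c1ccccc1 | starting material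
19 | (12E)-18,19-diacetoxy-8-oxo-15,17-dinor-ent-labd-12-en-14-al | O=C/C(C)=C/C[C@@H]1C(=O)CC[C@@H]2C(COC(C)=O)(COC(C)=O)CCC[C@@]12C | intermediate
20 | methyltriphenylphosphonium bromide | C[P+](c1ccccc1)(c1ccccc1)c1ccccc1.[Br-] | starting material
21 | (12E)-18,19-diacetoxy-17-nor-ent-labda-12,14-dien-8-one (8-oxo diene diacetate, not isolated) | C=C/C(C)=C/C[C@@H]1C(=O)CC[C@@H]2C(COC(C)=O)(COC(C)=O)CCC[C@@]12C | intermediate
22 | ent-labda-8(17),12E,14-triene-18,19-diyl diacetate (CNP0129553.1) | C=C/C(C)=C/C[C@@H]1C(=C)CC[C@@H]2C(COC(C)=O)(COC(C)=O)CCC[C@@]12C | target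

**Step count and risks**

Total step count: 12. Longest linear sequence: 12 steps, from andrographolide 1 to 22.

Steps most likely to fail:

Step 5 (key step). C–H cleavage at C18 may be slower than loss of the Si–H function (redistribution at silicon, hydrosilylation of the neighbouring C19 acetate, adventitious hydrolysis), or the catalyst may be held back by the acetal and ester oxygens, so that only 7 is recovered after work-up. The fallback sets out from 7, comes back at 13 and puts the C18 oxygen in by oxime-directed palladium C–H acetoxylation. Alcohol 7 would be oxidised with Dess–Martin periodinane (CH2Cl2, NaHCO3) to the 3-ketone F1, which with NH2OH·HCl and NaOAc in MeOH should give the (E)-oxime F2. In AcOH/Ac2O the oxime would be acetylated in the flask, and Pd(OAc)2 (cat.) with PhI(OAc)2 at 80–100 °C should acetoxylate the C18 methyl through a five-membered N–Pd–C18 palladacycle of divalent palladium that is oxidised to tetravalent palladium before C–O bond formation, giving the O-acetyl oxime 18,19-diacetate F3. Buffered aqueous TiCl3/NH4OAc in THF should cleave the N–O bond and hydrolyse the imine to the 3-ketone 18,19-diacetate F4. NaBH4 in MeOH at 0 °C should deliver hydride axially and give the equatorial alcohol 13; its C3 epimer would serve as well, since step 9 removes that centre.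

Step 12. The basic ylide may enolise the hindered C8 ketone, which would stall the second olefination and open C9 to epimerisation, or it may attack the acetates during the warming that the ketone needs. The fallback sets out from 19 and ends at 22 by separating the two olefinations. Methylenetriphenylphosphorane (1.05 equiv, THF, −78 °C) would convert only the enal aldehyde, and the dienone 21 would be isolated. The ketone would then be methylenated with the non-basic Zn/CH2Br2/TiCl4 reagent in THF/CH2Cl2 at rt, which tolerates esters and does not enolise ketones. This fallback makes no new compound (F0).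

Step 7. Discrimination between the primary O18 and the secondary O3 may be incomplete, or acetyl may migrate onto O3 across the 1,3-diol, giving material that cannot be deoxygenated at C3. The fallback sets out from 11, comes back at 15 and replaces steps 7 to 9 by a regioselective deoxygenation of the diol. 1,1'-Thiocarbonyldiimidazole in toluene at 80 °C would give the cyclic 3,18-thionocarbonate F5. With Bu3SnH and AIBN in refluxing toluene the adduct radical should fragment towards the secondary C3 radical and not the primary C18 radical, and after loss of carbonyl sulfide and destannylation on work-up the 3-deoxy 18-alcohol F6 should result. Ac2O, pyridine and DMAP would then give 15.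

**Further compounds**

F1 | step 5 | 19-acetoxy-8,8:12,12-bis(ethylenedioxy)-13,14,15,16,17-pentanor-ent-labdan-3-one | C4(OCCO4)C[C@@H]1C3(OCCO3)CC[C@@H]2[C@](C)(COC(C)=O)C(=O)CC[C@@]12C
F2 | step 5 | (3E)-oxime of 19-acetoxy-8,8:12,12-bis(ethylenedioxy)-13,14,15,16,17-pentanor-ent-labdan-3-one | C4(OCCO4)C[C@@H]1C3(OCCO3)CC[C@@H]2[C@](C)(COC(C)=O)/C(=N/O)CC[C@@]12C
F3 | step 5 | (3E)-O-acetyl oxime of 18,19-diacetoxy-8,8:12,12-bis(ethylenedioxy)-13,14,15,16,17-pentanor-ent-labdan-3-one | C4(OCCO4)C[C@@H]1C3(OCCO3)CC[C@@H]2C(COC(C)=O)(COC(C)=O)/C(=N/OC(C)=O)CC[C@@]12C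
F4 | step 5 | 18,19-diacetoxy-8,8:12,12-bis(ethylenedioxy)-13,14,15,16,17-pentanor-ent-labdan-3-one | C4(OCCO4)C[C@@H]1C3(OCCO3)CC[C@@H]2C(COC(C)=O)(COC(C)=O)C(=O)CC[C@@]12C
F5 | step 7 | cyclic 3,18-thionocarbonate of 19-acetoxy-8,8:12,12-bis(ethylenedioxy)-13,14,15,16,17-pentanor-ent-labdane-3,18-diol | C4(OCCO4)C[C@@H]1C3(OCCO3)CC[C@@H]2[C@@]3(COC(C)=O)COC(=S)O[C@@H]3CC[C@@]12C
F6 | step 7 | 19-acetoxy-8,8:12,12-bis(ethylenedioxy)-13,14,15,16,17-pentanor-ent-labdan-18-ol | C4(OCCO4)C[C@@H]1C3(OCCO3)CC[C@@H]2[C@](CO)(COC(C)=O)CCC[C@@]12C
F0 | step 12 | none | none
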